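## Structural features

The target is a single carbocycle, a cyclohex-4-ene (ring atoms C1–C6, alkene C4=C5), with one exocyclic carbon, C7, on the fully substituted C1. Four contiguous stereocentres, C6–C1–C2–C3, each carry oxygen, and the oxygens alternate faces (O6 and O2 on the face of C7, O1 and O3 on the other), so every vicinal pair is trans; the absolute configuration is 1S,2S,3R,6R in this numbering. The ring oxygens are in three different states (free allylic hydroxyl at C6, free tertiary hydroxyl at C1, acetate at C2, benzoate at C3) beside a primary benzoate on C7, so telling the oxygens apart is as much a problem as stereocontrol. Fragile points are acyl migration between neighbouring oxygens under base (O3 to O2, O2 to O1, O7 to O6), ionisation of the allylic C3 ester or C6 carbinol under acid or with zerovalent palladium, and aromatisation by loss of two oxygens. The real difficulty is the quaternary carbinol C1, flanked by stereocentres on both sides, inside an all-trans array that should be reached without a long protecting-group sequence. The key step exploits that O6/O1 and O2/O3 are each the trans pair left when an oxirane is opened by SN2 attack at its allylic end (C6 and C3). Closing them back gives the C1–O–C6 and C2–O–C3 oxiranes on opposite faces of the ring, which is the anti-dioxide of an aromatic ring, so one oxygen transfer to C2=C3 of the arene 1,6-oxide can write all four stereocentres.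

## Logic of the disconnections

18 back to 17. The C6–O bond of the free allylic hydroxyl is cut and O1 is reconnected to C6 as an oxirane. The C1/C6 trans-diol is what an anti opening at the allylic end of that oxirane leaves, and while both hydroxyls are hidden in one ring neither needs protection during ester placement. The gain is two hydroxyls and their trans relation folded into one functional group. The forward hydration must break C6–O and not C1–O, invert C6, and avoid allylic transposition and acyl migration.

17 back to 15 and 16. The acetyl C–O bond at O2 is cut. O2 is the only free hydroxyl of 15, so no site selection is needed. The gain is one acyl group less. The forward acylation must work on a hindered secondary alcohol next to the quaternary C1 without moving the neighbouring oxirane or the C3 ester.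

15 back to 13 and 14. The C3–O bond to the benzoate is cut. O2 and O3 are trans, and C3 is the allylic, less hindered end of a C2–O–C3 oxirane. The gain is that two different esters on C2 and C3 derive from one oxirane, and two stereocentres become a cis ring fusion. The forward opening must go at C3 and not at C6 (the allylic end of the other oxirane), C5 (conjugate opening) or C2, with inversion and under conditions that do not let the C2 alkoxide attack C1.

13 back to 11 (through 12). The C2–O and C3–O bonds of the second oxirane are cut, which removes one oxygen atom. What remains is the 1,6-oxide of a benzene ring, whose only stereogenic element is configurationally mobile. The gain is the largest of the plan: four fixed stereocentres reduce to a racemising pair on an aromatic-derived C14 frame. The forward oxygen transfer must choose one enantiomer of a racemising substrate, C2=C3 over C4=C5, the face anti to the existing oxide, and the oxide tautomer over 12.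

11 back to 9 (through 10). The C2=C3 and C4=C5 π bonds are traced to C3–Br and C4–Br bonds with hydrogens on C2 and C5. An arene oxide cannot be made from the arene, so the diene must be unveiled last from a saturated ring that already holds the oxirane. The gain is a stable precursor. The forward double elimination must run under strictly non-acidic conditions, because 11 isomerises to a phenol with acid.

9 back to 8. The two C–Br bonds are cut. A vicinal dibromide is the adduct of the isolated C3=C4 alkene, and any trans diastereomer serves. The forward addition must leave the oxirane closed.

8 back to 6 and 7. The ester C–O bond at O7 is cut. The benzoate is the one the target carries at C7, so it is not a protecting group and costs no later step. It is put on only after the free hydroxyl has directed the epoxidation. The forward acylation must not open the oxirane.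

6 back to 5. The two C–O bonds of the C1–O–C6 oxirane are cut. The free allylic hydroxyl of 5 singles out C1=C6 from the two alkenes, which is more reliable than electronic discrimination on the ester. The gain is an achiral diene alcohol. The forward step needs only chemoselectivity; a racemate is wanted, since the configuration becomes mobile at 11.

5 back to 3 (through 4). The two C7–H bonds are traced to the ester. The ester is what makes the cycloaddition work. The forward reduction must be 1,2 and leave the skipped diene alone.

3 back to 1 and 2. The C1–C2 and C5–C6 ring bonds are cut in a [4+2] sense. This gives the 1,4-diene with the C7 carbon on an sp2 ring carbon directly from two C4 feedstocks. The forward cycloaddition must stop at the skipped diene without aromatisation.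

## Other disconnections considered

Alternative 1: The cut is the C1–C6 ring bond, traced to the ring O–C4 bond of a six-membered lactone A2 whose carbonyl carbon becomes C7 and whose C4 carries an (E)-2-alkoxyvinyl group (C5=C6). Forward, A2 is enolised and O-silylated in the flask and undergoes an Ireland–Claisen [3,3] shift through a boat enforced by the C2–C3 tether; C1–C6 forms, O–C4 breaks and C4=C5 appears, giving A1.
- In favour: C2 and C3 come from the chiral pool, so the absolute configuration is secure from the start. On this point the alternative is better than the chosen plan, whose absolute configuration rests on one untested catalytic event. C1 and C6 are set together in a concerted shift of a known class.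
- Against: C7 arrives as a carboxylic acid and must be reduced and benzoylated. All four oxygens are ethers, and the two identical silyl ethers at C2 and C3 must later be told apart for acetate and benzoate. The enolate of A2 has a β-silyloxy group at C2 that can be expelled before silylation.
- Structure: A1 holds the ring and the four stereocentres but with C7 at the wrong oxidation level and every oxygen masked, whereas 13 is two ring openings and one acetylation from 18 with no protecting group.
- Mechanism: a thermal pericyclic shift with a predictable transition-state shape would be more reliable than oxygen transfer to a racemising substrate.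
- Step economy: roughly twice the ten steps of the chosen plan would be expected (about ten to A2, the shift, about seven afterwards).

Alternative 2: The cut is C5–C6. The open-chain aldehyde A4, with a (Z)-alkenyl iodide at C5, would be closed with CrCl2 and catalytic NiCl2. The C5–I bond adds oxidatively to zerovalent nickel, the alkenyl group passes to trivalent chromium, and this adds to the C6 aldehyde to give A3.
- In favour: esters tolerate the reagent, so A3 already carries the acetate and both benzoates and is one desilylation from 18. This is the shortest endgame of all plans and better than the three steps after 13. The alkene geometry is fixed in the iodide, and the absolute configuration again comes from the chiral pool.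
- Against: the C6 configuration depends on the facial choice at an α-quaternary, α-silyloxy aldehyde inside a forming ring, with no strong control element. The quaternary C1 must be built stereoselectively on an open chain, so the hardest problem is moved and not solved. Three acyl groups on adjacent oxygens would have to survive the whole chain synthesis without migrating.
- Structure: A3 is closer to 18 than 13 is.
- Mechanism: a known closure with uncertain diastereoselectivity stands against a new step whose facial sense is fixed by the substrate.
- Step economy: the endgame wins, but the route to A4 would be long, so the total should exceed ten steps clearly.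

Alternative 3: The cuts are C1–C7 and C7–O of a spiro-oxirane. LiCH2Cl (from ICH2Cl and MeLi·LiBr at low temperature) would add to the C1 ketone of A6 along the axial direction, and the alkoxide would displace chloride to give A5.
- In favour: the quaternary centre is made late on a rigid ring by a small nucleophile. The spiro-oxirane would then take benzoate at its primary C7 end, which is a more secure site selection than the C3-versus-C6 choice in 13; on that step the alternative is better. The reaction type is known.
- Against: A6 is a β,γ-unsaturated ketone with oxygen on both α-carbons. Enolisation by the basic carbenoid would epimerise C2 or C6, expel the C3 silyloxy group and lead towards an aromatic ring. The silyl ethers at C3 and C6 of A5 are identical although one must become a benzoate and the other stay a hydroxyl.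
- Structure: A5 has the full carbon frame but needs five to six further steps with one difficult differentiation.
- Mechanism: known but run on a fragile substrate, against new but run on a substrate with no enolisable position.
- Step economy: the chosen plan is shorter both before and after the key step.

Key step: step 7

Remark (numbering): ring atoms keep the labels C1 (carries C7), C2, C3, C4, C5, C6 of the target in every compound; descriptors in names follow systematic numbering.

Remark (structures): the configurations of 11, 13 and 18 were checked against each other atom by atom and agree (first oxide on the face of O1, second oxide on the face of O2), so no structure needed correction; 6, 8, 9 and 10 are racemates drawn as one enantiomer.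

Remark (catalyst, assumption): ketone K is the glucose-derived 4,5-O-isopropylidene pyranos-3-ulose spiro-fused at its anomeric carbon to an N-(4-methylphenyl)oxazolidin-2-one. The L-glucose-derived antipode, SMILES O1C[C@@H]2OC(C)(C)O[C@@H]2C(=O)[C@]13CN(c4ccc(C)cc4)C(=O)O3, is assumed, because the spiro model with the vinyl substituent next to the oxazolidinone predicts it to deliver oxygen to the required face of C2=C3. This sense should be confirmed on the first run and the antipode taken if it is opposite.

## Route

Step 1
Reactants: 1 buta-1,3-diene; 2 methyl propiolate
Product: 3 methyl cyclohexa-1,4-diene-1-carboxylate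
Conditions: 1 (3 equiv), PhMe, hydroquinone (cat.), sealed vessel, 110 °C
Reagents that add atoms: none
Why: Thermal Diels–Alder cycloaddition of the diene to the electron-poor alkyne forms C1–C2 and C5–C6 and gives the skipped diene with the ester on sp2 C1; the inhibitor suppresses diene polymerisation, air is excluded to prevent aromatisation, and no stereocentre is formed.

Step 2
Reactants: 3 methyl cyclohexa-1,4-diene-1-carboxylate
Product: 5 cyclohexa-1,4-dien-1-ylmethanol, via cyclohexa-1,4-diene-1-carbaldehyde 4 (not isolated)
Conditions: i-Bu2AlH (2.3 equiv), CH2Cl2, −78 → 0 °C; aq. KNaC4H4O6 work-up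
Reagents that add atoms: none
Why: 1,2-Reduction of the conjugated ester by the aluminium hydride passes through aldehyde 4 to the allylic alcohol without touching either alkene; the hydroxyl is the directing group for step 3.

Step 3
Reactants: 5 cyclohexa-1,4-dien-1-ylmethanol
Product: 6 rac-[(1S,6S)-7-oxabicyclo[4.1.0]hept-3-en-1-yl]methanol
Conditions: VO(acac)2 (2 mol%), t-BuOOH (1.2 equiv), CH2Cl2, 0 °C → rt
Reagents that add atoms: tert-butyl hydroperoxide, CC(C)(C)OO
Why: Hydroxyl-directed vanadium-catalysed epoxidation: the vanadium alkoxide of 5 delivers the peroxide oxygen only to the allylic C1=C6 bond and leaves the isolated C3=C4 bond. C1 and C6 are formed as a racemate on purpose, because their configuration becomes mobile at 11.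

Step 4
Reactants: 6 rac-[(1S,6S)-7-oxabicyclo[4.1.0]hept-3-en-1-yl]methanol; 7 benzoyl chloride
Product: 8 rac-[(1S,6S)-7-oxabicyclo[4.1.0]hept-3-en-1-yl]methyl benzoate
Conditions: 7 (1.1 equiv), pyridine, DMAP (cat.), CH2Cl2, 0 °C
Reagents that add atoms: none
Why: DMAP-catalysed acylation of the primary alcohol installs the C7 benzoate of the target at once, so no protecting group is spent; the basic medium keeps the oxirane closed.

Step 5
Reactants: 8 rac-[(1S,6S)-7-oxabicyclo[4.1.0]hept-3-en-1-yl]methyl benzoate
Product: 9 rac-[(1S,3R,4R,6S)-3,4-dibromo-7-oxabicyclo[4.1.0]heptan-1-yl]methyl benzoate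
Conditions: Br2 (1.0 equiv), solid NaHCO3, CH2Cl2, −78 °C, dark
Reagents that add atoms: bromine, BrBr
Why: Electrophilic anti addition through the bromonium ion gives the trans-3,4-dibromide; the diastereomer with the opposite sense relative to the oxirane may accompany it and converges in step 6. The oxirane survives because HBr is scavenged and the temperature is low.

Step 6
Reactants: 9 rac-[(1S,3R,4R,6S)-3,4-dibromo-7-oxabicyclo[4.1.0]heptan-1-yl]methyl benzoate
Product: 11 [(1S,6S)-7-oxabicyclo[4.1.0]hepta-2,4-dien-1-yl]methyl benzoate as its rapidly interconverting racemate, via allylic bromide 10 (not isolated)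
Conditions: DBU (3 equiv), THF, 0 °C → rt; filtration through basic Al2O3, base-washed glassware, used at once
Reagents that add atoms: none
Why: Two successive E2 dehydrobrominations by the amidine base remove H5 and then H2 (both next to an oxirane carbon) and unveil the C2=C3–C4=C5 diene, the established type of route to arene oxides. No acid is present at any point, since 11 isomerises to a phenol with acid.

Step 7
Reactants: 11 [(1S,6S)-7-oxabicyclo[4.1.0]hepta-2,4-dien-1-yl]methyl benzoate
Product: 13 [(1S,2S,4S,7S)-3,8-dioxatricyclo[5.1.0.0(2,4)]oct-5-en-1-yl]methyl benzoate (anti-1,6:2,3-dioxide), via oxepin-2-ylmethyl benzoate 12 (not isolated)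
Conditions: ketone K (0.3 equiv), KHSO5 (as 2KHSO5·KHSO4·K2SO4, 1.6 equiv), K2CO3, Bu4NHSO4 (cat.), MeOCH2CH2OMe/CH2(OMe)2 3:1, aq. K2CO3–AcOH buffer (pH 8), −10 °C
Reagents that add atoms: potassium peroxymonosulfate, [K+].[O-]S(=O)(=O)OO
Why: Proposed new method: KHSO5 converts ketone K into its chiral dioxirane, which passes one oxygen atom to C2=C3 of 11 through a spiro transition state, so that C2–O and C3–O form together and the second oxirane closes by a concerted [2+1] atom transfer (no open intermediate, hence a cis ring fusion at C2/C3). The closest known reaction type is the asymmetric epoxidation of cis-olefins and conjugated cis-dienes by this ketone class; what is new is its coupling to the oxide–oxepin valence tautomerism, which exchanges 11 with its mirror image through achiral 12 much faster than oxygen transfer, so that the faster-reacting enantiomer is continuously refilled (Curtin–Hammett, dynamic kinetic resolution). C2 and C3 are set anti to the existing oxirane by the substrate, whose C1/C6 oxygen covers its own face while C7 lies near the ring plane; C1 and C6, mobile until now, are fixed by the catalyst, because only in 11 is the catalyst's preferred olefin face (vinyl group C4=C5 next to the oxazolidinone) also the anti face of C2=C3. Needed beyond this are selectivity for the oxide tautomer over the enol-ether bonds of 12 (the cold aqueous medium shifts the equilibrium towards the oxide), for C2=C3 over C4=C5, and for a single oxygen transfer (C4=C5 of 13 is deactivated by two allylic oxiranes). Site selection is the one point the substrate does not secure, since C7 slightly shields C2=C3; the same facial preference, however, pairs C4=C5 with the mirror-image oxide, so that any shortfall should surface as a separable constitutional isomer and not as the enantiomer of 13.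

Step 8
Reactants: 13 [(1S,2S,4S,7S)-3,8-dioxatricyclo[5.1.0.0(2,4)]oct-5-en-1-yl]methyl benzoate; 14 benzoic acid
Product: 15 [(1R,2S,3R,6S)-3-benzoyloxy-2-hydroxy-7-oxabicyclo[4.1.0]hept-4-en-1-yl]methyl benzoate
Conditions: 14 (3 equiv), Bu4N+ PhCO2− (0.3 equiv), MeCN, 45 °C
Reagents that add atoms: none
Why: SN2 opening of a vinyl oxirane by carboxylate with the acid as proton source: benzoate attacks allylic C3 anti to the departing oxygen, which inverts C3 and leaves O2 and O3 trans. C6, the other allylic oxirane carbon, is shielded by the quaternary C1 and by C7 on the face of attack, and the acidic buffer keeps O2 protonated so that neither oxirane migration nor acyl shift sets in.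

Step 9
Reactants: 15 [(1R,2S,3R,6S)-3-benzoyloxy-2-hydroxy-7-oxabicyclo[4.1.0]hept-4-en-1-yl]methyl benzoate; 16 acetic anhydride
Product: 17 [(1S,2S,3R,6S)-2-acetyloxy-3-benzoyloxy-7-oxabicyclo[4.1.0]hept-4-en-1-yl]methyl benzoate
Conditions: 16 (2 equiv), pyridine, DMAP (0.1 equiv), CH2Cl2, 0 °C → rt
Reagents that add atoms: none
Why: DMAP-catalysed acetylation of the only free hydroxyl; no stereocentre is touched and the weak base does not trigger oxirane migration.

Step 10
Reactants: 17 [(1S,2S,3R,6S)-2-acetyloxy-3-benzoyloxy-7-oxabicyclo[4.1.0]hept-4-en-1-yl]methyl benzoate
Product: 18 [(1S,2R,5R,6S)-6-acetyloxy-5-benzoyloxy-1,2-dihydroxycyclohex-3-en-1-yl]methyl benzoate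
Conditions: HClO4 (0.05 M), THF/H2O 3:1, 0 °C → rt
Reagents that add atoms: water, O
Why: Acid-catalysed hydration of a vinyl oxirane: the protonated oxirane opens at allylic C6, because C1 is tertiary but deactivated by the acyloxy-bearing C2 and C7. Water enters anti to the leaving oxygen, which inverts C6 and puts O6 trans to the retained O1.

## Compound list

1 | buta-1,3-diene | C=CC=C | starting material
2 | methyl propiolate | C#CC(=O)OC | starting material
3 | methyl cyclohexa-1,4-diene-1-carboxylate | COC(=O)C1=CCC=CC1 | intermediate
4 | cyclohexa-1,4-diene-1-carbaldehyde (formed and consumed in step 2) | O=CC1=CCC=CC1 | intermediate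
5 | cyclohexa-1,4-dien-1-ylmethanol | OCC1=CCC=CC1 | intermediate
6 | rac-[(1S,6S)-7-oxabicyclo[4.1.0]hept-3-en-1-yl]methanol (one enantiomer drawn) | OC[C@@]12CC=CC[C@@H]1O2 | intermediate
7 | benzoyl chloride | O=C(Cl)c1ccccc1 | starting material
8 | rac-[(1S,6S)-7-oxabicyclo[4.1.0]hept-3-en-1-yl]methyl benzoate (one enantiomer drawn) | O=C(OC[C@@]12CC=CC[C@@H]1O2)c1ccccc1 | intermediate
9 | rac-[(1S,3R,4R,6S)-3,4-dibromo-7-oxabicyclo[4.1.0]heptan-1-yl]methyl benzoate (trans-dibromide; the 3S,4S diastereomer may accompany it) | O=C(OC[C@@]12C[C@@H](Br)[C@H](Br)C[C@@H]1O2)c1ccccc1 | intermediate
10 | rac-[(1S,3R,6S)-3-bromo-7-oxabicyclo[4.1.0]hept-4-en-1-yl]methyl benzoate (allylic bromide, formed and consumed in step 6) | O=C(OC[C@@]12C[C@@H](Br)C=C[C@@H]1O2)c1ccccc1 | intermediate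
11 | [(1S,6S)-7-oxabicyclo[4.1.0]hepta-2,4-dien-1-yl]methyl benzoate (arene 1,6-oxide; obtained as the racemate in fast exchange, reacting enantiomer drawn) | C1=CC=C[C@@H]2O[C@]12COC(=O)c1ccccc1 | intermediate
12 | oxepin-2-ylmethyl benzoate (valence tautomer, racemisation relay in step 7) | O=C(OCC1=CC=CC=CO1)c1ccccc1 | intermediate
13 | [(1S,2S,4S,7S)-3,8-dioxatricyclo[5.1.0.0(2,4)]oct-5-en-1-yl]methyl benzoate (anti-1,6:2,3-dioxide) | O1[C@H]2[C@@H]1C=C[C@@H]1O[C@@]12COC(=O)c1ccccc1 | intermediate
14 | benzoic acid | OC(=O)c1ccccc1 | starting material
15 | [(1R,2S,3R,6S)-3-benzoyloxy-2-hydroxy-7-oxabicyclo[4.1.0]hept-4-en-1-yl]methyl benzoate | O[C@H]1[C@H](OC(=O)c2ccccc2)C=C[C@@H]2O[C@]12COC(=O)c1ccccc1 | intermediate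
16 | acetic anhydride | CC(=O)OC(C)=O | starting material
17 | [(1S,2S,3R,6S)-2-acetyloxy-3-benzoyloxy-7-oxabicyclo[4.1.0]hept-4-en-1-yl]methyl benzoate | CC(=O)O[C@H]1[C@H](OC(=O)c2ccccc2)C=C[C@@H]2O[C@]12COC(=O)c1ccccc1 | intermediate
18 | [(1S,2R,5R,6S)-6-acetyloxy-5-benzoyloxy-1,2-dihydroxycyclohex-3-en-1-yl]methyl benzoate | CC(=O)O[C@H]1[C@H](OC(=O)c2ccccc2)C=C[C@@H](O)[C@@]1(O)COC(=O)c1ccccc1 | target

## Step count and least certain steps

Total: 10 steps. Longest linear sequence: 10 steps, from 1 and 2; 7, 14 and 16 are commercial acylating agents.

**Step 7 (key step, new method).** Four processes could defeat it: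
- oxygen transfer to the enol-ether bonds of the oxepin tautomer, followed by ring cleavage to open-chain dicarbonyl material;
- oxygen transfer to C4=C5 of the mirror-image oxide, which the catalyst's facial preference also allows, so that the constitutional isomer grows at the expense of 13;
- isomerisation of the arene oxide to a phenol in the aqueous medium;
- weak facial discrimination by a ketone never tried on this substrate class.

The fallback uses known reaction types only and sets out from 11. Sensitised photo-oxygenation (O2, tetraphenylporphyrin, visible light, CH2Cl2, −40 °C) adds singlet oxygen across C2 and C5 on the face anti to the oxirane and should give the endoperoxide rac-(2,5-epidioxy-1,6-epoxycyclohex-3-en-1-yl)methyl benzoate F1. PPh3 (1 equiv, CH2Cl2, −40 → 0 °C) then attacks the less hindered peroxide oxygen on C5, and the C2 alkoxide closes onto C3 with allylic shift and loss of the phosphine oxide. This gives the racemic anti-dioxide, that is 13 together with its mirror image [(1R,2R,4R,7R)-3,8-dioxatricyclo[5.1.0.0(2,4)]oct-5-en-1-yl]methyl benzoate F2. Preparative chromatography on a chiral stationary phase (cellulose tris(3,5-dimethylphenylcarbamate)) separates the two, and the route is rejoined at 13. Site and face selection then rest on the substrate alone; the price is two more operations and at most half of the material.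

**Step 8.** Benzoate may attack C6 of the other oxirane or open the 2,3-oxirane with allylic shift at C5. If the medium becomes basic, the C2 alkoxide may attack C1 and move the oxirane, or the C3 benzoate may shift to O2. The fallback sets out from 13 and separates ring opening from acylation. Hydrolysis in neutral buffer (KH2PO4/K2HPO4, pH 7, MeCN/H2O, 40 °C), where the smallest nucleophile is steered by sterics alone, should open C3 and give [(1R,2S,3R,6S)-2,3-dihydroxy-7-oxabicyclo[4.1.0]hept-4-en-1-yl]methyl benzoate F3. Benzoylation with 7 (1.0 equiv, 2,4,6-collidine, CH2Cl2, −40 °C) at the allylic, less hindered O3 then returns to the route at 15. This fallback rests on the same C3-over-C6 steric preference as step 8 and does not cure a failure of that preference.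

**Step 10.** Ionisation at C6 may run ahead of water capture, which would allow capture at C4 with allylic shift, capture syn to the leaving oxygen, or participation of the C7 benzoate with acyl migration to O6. The fallback sets out from 17. Anhydrous CF3CO2H (CH2Cl2, −20 °C) opens the oxirane by collapse of a tight ion pair at C6 and should give [(1S,2R,5R,6S)-6-acetyloxy-5-benzoyloxy-1-hydroxy-2-(trifluoroacetyloxy)cyclohex-3-en-1-yl]methyl benzoate F4. Its trifluoroacetate alone is cleaved by KHCO3 in MeOH at 0 °C, which returns to the route at 18.

**Step 6.** The second elimination may stall, the amidine may substitute the allylic bromide 10, or 11 may isomerise to the phenol during isolation. The fallback sets out from 8. Radical allylic bromination (N-bromosuccinimide, AIBN, solid K2CO3, PhCF3, 80 °C) should give rac-[(1S,5R,6R)-5-bromo-7-oxabicyclo[4.1.0]hept-3-en-1-yl]methyl benzoate F5, together with its allylic isomer 10. A single dehydrobromination (DBU, THF, 0 °C), 1,4 from F5 or 1,2 from 10, returns to the route at 11 with only one elimination to complete.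

## Further compounds

F1 | step 7 | rac-(2,5-epidioxy-1,6-epoxycyclohex-3-en-1-yl)methyl benzoate (peroxide bridge anti to the oxirane; one enantiomer drawn) | O=C(OC[C@]12O[C@H]1[C@@H]3OO[C@H]2C=C3)c1ccccc1
F2 | step 7 | [(1R,2R,4R,7R)-3,8-dioxatricyclo[5.1.0.0(2,4)]oct-5-en-1-yl]methyl benzoate (enantiomer of 13) | O1[C@@H]2[C@H]1C=C[C@H]1O[C@]12COC(=O)c1ccccc1
F3 | step 8 | [(1R,2S,3R,6S)-2,3-dihydroxy-7-oxabicyclo[4.1.0]hept-4-en-1-yl]methyl benzoate | O[C@H]1[C@H](O)C=C[C@@H]2O[C@]12COC(=O)c1ccccc1
F4 | step 10 | [(1S,2R,5R,6S)-6-acetyloxy-5-benzoyloxy-1-hydroxy-2-(trifluoroacetyloxy)cyclohex-3-en-1-yl]methyl benzoate | CC(=O)O[C@H]1[C@H](OC(=O)c2ccccc2)C=C[C@@H](OC(=O)C(F)(F)F)[C@@]1(O)COC(=O)c1ccccc1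
F5 | step 6 | rac-[(1S,5R,6R)-5-bromo-7-oxabicyclo[4.1.0]hept-3-en-1-yl]methyl benzoate (C5 epimer may accompany it; one enantiomer drawn) | O=C(OC[C@@]12CC=C[C@@H](Br)[C@@H]1O2)c1ccccc1
A1 | alternative 1 | (1S,2S,3R,6R)-2,3-bis(tert-butyldimethylsilyloxy)-1,6-bis[(4-methoxyphenyl)methoxy]cyclohex-4-ene-1-carboxylic acid | CC(C)(C)[Si](C)(C)O[C@H]1[C@H](O[Si](C)(C)C(C)(C)C)C=C[C@@H](OCc2ccc(OC)cc2)[C@@]1(OCc1ccc(OC)cc1)C(=O)O
A2 | alternative 1 | (4R,5R,6S)-4,5-bis(tert-butyldimethylsilyloxy)-3-[(4-methoxyphenyl)methoxy]-6-{(E)-2-[(4-methoxyphenyl)methoxy]ethenyl}oxan-2-one (either C3 epimer) | O=C1O[C@@H](/C=C/OCc2ccc(OC)cc2)[C@@H](O[Si](C)(C)C(C)(C)C)[C@H](O[Si](C)(C)C(C)(C)C)C1OCc1ccc(OC)cc1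
A3 | alternative 2 | [(1S,2R,5R,6S)-6-acetyloxy-5-benzoyloxy-2-hydroxy-1-(triethylsilyloxy)cyclohex-3-en-1-yl]methyl benzoate | CC(=O)O[C@H]1[C@H](OC(=O)c2ccccc2)C=C[C@@H](O)[C@@]1(O[Si](CC)(CC)CC)COC(=O)c1ccccc1
A4 | alternative 2 | (2R,3S,4R,5Z)-3-acetyloxy-4-benzoyloxy-2-(benzoyloxymethyl)-6-iodo-2-(triethylsilyloxy)hex-5-enal | CC(=O)O[C@@H]([C@H](OC(=O)c1ccccc1)/C=C\I)[C@](O[Si](CC)(CC)CC)(COC(=O)c1ccccc1)C=O
A5 | alternative 3 | (3R,4R,7R,8S)-4,7-bis(tert-butyldimethylsilyloxy)-8-[(4-methoxyphenyl)methoxy]-1-oxaspiro[2.5]oct-5-ene | COc1ccc(CO[C@H]2[C@H](O[Si](C)(C)C(C)(C)C)C=C[C@@H](O[Si](C)(C)C(C)(C)C)[C@@]23CO3)cc1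
A6 | alternative 3 | (2R,5R,6S)-2,5-bis(tert-butyldimethylsilyloxy)-6-[(4-methoxyphenyl)methoxy]cyclohex-3-en-1-one | COc1ccc(CO[C@H]2[C@H](O[Si](C)(C)C(C)(C)C)C=C[C@@H](O[Si](C)(C)C(C)(C)C)C2=O)cc1
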